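**Retrosynthetic overview**
- The C8 hydroperoxide and the 6E alkene come last, from a Schenck ene reaction of singlet oxygen on the macrocyclic 7E trisubstituted alkene.
- The 14-membered ring is closed by ring-closing metathesis at C7=C8 (terminal butenyl alkene onto a 1,1-disubstituted alkene); C15 is then equilibrated.
- The 11,12-epoxide comes from a Shi epoxidation; the C4 carbinol from a Felkin–Anh Grignard addition to a lactone-bearing methyl ketone.
- The C12–C13 bond is a Negishi sp3–sp2 coupling of a lactone iodide (from (R)-carvone) with an E vinyl iodide (from but-2-yn-1-ol).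
- Ring order: δ-lactone first (bridged on the carvone ring, which is then cleaved), epoxide second, 14-membered carbocycle last.

Locants: cembrane numbering is used (C1 ring-fusion CH, C3 lactone carbinol, C4 tertiary carbinol, C8 hydroperoxide carbon, C11/C12 epoxide, C15 lactone α-carbon, C16 lactone C=O); the carvone-derived compounds are carried as C15 epimer mixtures from the hydroboration until the ring-closing step.

**Step 1**
Reactants: 1 (R)-(−)-carvone
Product: 2 (1R,5R)-cis-carveol
Conditions: NaBH4, CeCl3·7H2O, MeOH, −78→0 °C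
Reagents that add atoms: none
Why: Luche 1,2-reduction in which hydride is delivered axially, anti to the isopropenyl group, so the new carbinol centre (future C3) is formed cis to it (about 95:5).

**Step 2**
Reactants: 2 (1R,5R)-cis-carveol
Product: 4 (1R,5R)-5-[(2RS)-1-hydroxypropan-2-yl]-2-methylcyclohex-2-en-1-ol, via borane adduct 3 (not isolated)
Conditions: 9-BBN (2.2 equiv), THF, 0→25 °C; then NaOH, H2O2, 0→25 °C
Reagents that add atoms: hydrogen peroxide, OO
Why: Brown hydroboration–oxidation in which bulky 9-BBN adds anti-Markovnikov only to the 1,1-disubstituted isopropenyl group (the trisubstituted ring alkene is untouched), the new C15 centre forming as a near 1:1 mixture that is corrected in step 14.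

**Step 3**
Reactants: 4 (1R,5R)-5-[(2RS)-1-hydroxypropan-2-yl]-2-methylcyclohex-2-en-1-ol
Product: 6 (1R,5R)-4,8-dimethyl-2-oxabicyclo[3.3.1]non-7-en-3-one, via bridged lactol 5 (not isolated)
Conditions: TEMPO (0.2 equiv), PhI(OAc)2 (2.5 equiv), CH2Cl2, 25 °C
Reagents that add atoms: none
Why: TEMPO/PhI(OAc)2 oxidative lactonisation in which the unhindered primary alcohol is oxidised first, the aldehyde is trapped by the cis secondary hydroxyl as a bridged lactol and this is oxidised on to the δ-lactone, which then protects both C3–O and C16.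

**Step 4**
Reactants: 6 (1R,5R)-4,8-dimethyl-2-oxabicyclo[3.3.1]non-7-en-3-one
Product: 8 (4R,6R)-6-acetyl-4-(2-hydroxyethyl)-3-methyloxan-2-one, via keto aldehyde 7 (not isolated)
Conditions: O3, CH2Cl2, −78 °C; PPh3, −78→25 °C; then NaBH(OAc)3, AcOH, 0→25 °C
Reagents that add atoms: ozone, [O-][O+]=O
Why: Ozonolysis with reductive work-up cleaves the only C=C bond to a methyl ketone and an aldehyde, and NaBH(OAc)3 then reduces the aldehyde chemoselectively (ketone and lactone are not reduced) under non-basic conditions that leave C1 and C3 untouched.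

**Step 5**
Reactants: 8 (4R,6R)-6-acetyl-4-(2-hydroxyethyl)-3-methyloxan-2-one
Product: 9 (4S,6R)-6-acetyl-4-(2-iodoethyl)-3-methyloxan-2-one
Conditions: I2, PPh3, imidazole, CH2Cl2, 0 °C
Reagents that add atoms: iodine, II
Why: Appel-type (Garegg–Samuelsson) iodination, an SN2 displacement of the primary oxyphosphonium by iodide that does not touch ketone, lactone or stereocentres (the descriptor at C4 changes only through CIP priority).

**Step 6**
Reactants: 10 but-2-yn-1-ol
Product: 11 tert-butyl(but-2-yn-1-yloxy)dimethylsilane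
Conditions: TBSCl, imidazole, CH2Cl2, 25 °C
Reagents that add atoms: tert-butyldimethylsilyl chloride, CC(C)(C)[Si](C)(C)Cl
Why: Imidazole-promoted silylation protects the hydroxyl so that it neither consumes nor misdirects the zirconium hydride in the next step.

**Step 7**
Reactants: 11 tert-butyl(but-2-yn-1-yloxy)dimethylsilane
Product: 13 tert-butyl{[(2E)-3-iodobut-2-en-1-yl]oxy}dimethylsilane, via alkenylzirconocene chloride 12 (not isolated)
Conditions: Cp2Zr(H)Cl (2 equiv), THF, 25→50 °C; then I2, 0 °C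
Reagents that add atoms: iodine, II
Why: Syn hydrozirconation puts zirconium on the less hindered, methyl-bearing alkyne carbon (excess reagent equilibrates to this regioisomer) and iodinolysis occurs with retention, fixing the E vinyl iodide.

**Step 8**
Reactants: 13 tert-butyl{[(2E)-3-iodobut-2-en-1-yl]oxy}dimethylsilane
Product: 14 (2E)-3-iodobut-2-en-1-ol
Conditions: Bu4NF, THF, 0 °C
Reagents that add atoms: none
Why: Fluoride-induced desilylation, driven by the strong Si–F bond, frees the allylic alcohol without touching the vinyl iodide.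

**Step 9**
Reactants: 14 (2E)-3-iodobut-2-en-1-ol
Product: 15 (2E)-1-bromo-3-iodobut-2-ene
Conditions: CBr4, PPh3, CH2Cl2, 0 °C
Reagents that add atoms: carbon tetrabromide, BrC(Br)(Br)Br
Why: Appel bromination of the primary allylic alcohol is an SN2 process with no allylic transposition and no loss of alkene geometry.

**Step 10**
Reactants: 15 (2E)-1-bromo-3-iodobut-2-ene
Product: 16 (2E)-2-iodo-6-methylhepta-2,6-diene
Conditions: 2-methylallylmagnesium chloride, THF, −78→0 °C
Reagents that add atoms: (2-methylprop-2-en-1-yl)magnesium chloride, CC(=C)C[Mg]Cl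
Why: Allyl–allyl Grignard coupling in which the symmetrical methallyl nucleophile displaces the primary allylic bromide (the iodine-bearing γ-carbon is blocked against SN2′) while the vinyl iodide is inert at low temperature.

**Step 11**
Reactants: 9 (4S,6R)-6-acetyl-4-(2-iodoethyl)-3-methyloxan-2-one; 16 (2E)-2-iodo-6-methylhepta-2,6-diene
Product: 18 (4R,6R)-6-acetyl-4-[(3E)-3,7-dimethylocta-3,7-dien-1-yl]-3-methyloxan-2-one, via alkylzinc iodide 17 (not isolated)
Conditions: Zn dust, LiCl, THF, 35 °C; then 16, PdCl2(dppf) (5 mol%), 25→45 °C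
Reagents that add atoms: none
Why: Negishi sp3–sp2 cross-coupling in which zinc inserts only into the primary carbon–iodine bond to give an alkylzinc that tolerates ketone and lactone, and palladium-catalysed coupling with the vinyl iodide proceeds with retention to set the E C11=C12 alkene.

**Step 12**
Reactants: 18 (4R,6R)-6-acetyl-4-[(3E)-3,7-dimethylocta-3,7-dien-1-yl]-3-methyloxan-2-one
Product: 19 (4R,6R)-4-[(3E)-3,7-dimethylocta-3,7-dien-1-yl]-6-[(2S)-2-hydroxyhex-5-en-2-yl]-3-methyloxan-2-one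
Conditions: but-3-enylmagnesium bromide (1.3 equiv), THF, −78 °C
Reagents that add atoms: but-3-en-1-ylmagnesium bromide, C=CCC[Mg]Br
Why: Grignard 1,2-addition under Felkin–Anh (Cornforth) control, in which the poorly chelating lactone C3–O bond lies anti to the incoming nucleophile and the nucleophile passes the C3–H to give the 4S tertiary carbinol, the ketone reacting far faster than the lactone at −78 °C.

**Step 13**
Reactants: 19 (4R,6R)-4-[(3E)-3,7-dimethylocta-3,7-dien-1-yl]-6-[(2S)-2-hydroxyhex-5-en-2-yl]-3-methyloxan-2-one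
Product: 20 (4R,6R)-6-[(2S)-2-hydroxyhex-5-en-2-yl]-3-methyl-4-{2-[(2S,3S)-2-methyl-3-(3-methylbut-3-en-1-yl)oxiran-2-yl]ethyl}oxan-2-one
Conditions: 1,2:4,5-di-O-isopropylidene-β-L-erythro-2,3-hexodiulo-2,6-pyranose (L-fructose-derived Shi ketone, 0.3 equiv), KHSO5 (as Oxone, 2KHSO5·KHSO4·K2SO4), K2CO3, Bu4NHSO4, MeCN/CH2(OMe)2/aq. Na2B4O7 buffer (pH 10.5), 0 °C
Reagents that add atoms: potassium peroxymonosulfate, [K+].[O-]S(=O)(=O)OO
Why: Shi asymmetric epoxidation in which the chiral dioxirane attacks the electron-rich E-trisubstituted alkene through the spiro transition state (the terminal and 1,1-disubstituted alkenes react much more slowly) and the L-series catalyst gives the (11S,12S) epoxide by catalyst control, the mirror sense of the R,R epoxides given by the D-fructose ketone.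

**Step 14**
Reactants: 20 (4R,6R)-6-[(2S)-2-hydroxyhex-5-en-2-yl]-3-methyl-4-{2-[(2S,3S)-2-methyl-3-(3-methylbut-3-en-1-yl)oxiran-2-yl]ethyl}oxan-2-one
Product: 22 (1R,3R,4S,7E,11S,12S,15S)-11,12-epoxy-4-hydroxycembr-7-en-16,3-olide, via C15-epimeric macrocycle 21 (not isolated)
Conditions: second-generation Hoveyda–Grubbs catalyst (10 mol%), toluene (1 mM), 80 °C; then DBU, 25 °C
Reagents that add atoms: none
Why: Ring-closing metathesis in which the ruthenium carbene formed at the terminal butenyl alkene closes onto the 1,1-disubstituted alkene at high dilution with loss of ethene to give the 14-membered ring, the E-trisubstituted C7=C8 isomer expected as the major product (about 3:1, the Z isomer removed on AgNO3-impregnated silica), after which DBU equilibrates C15 through the lactone enolate to the all-equatorial 15S epimer.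

**Step 15**
Reactants: 22 (1R,3R,4S,7E,11S,12S,15S)-11,12-epoxy-4-hydroxycembr-7-en-16,3-olide
Product: 23 (1R,3R,4S,6E,8S,11S,12S,15S)-11,12-epoxy-8-hydroperoxy-4-hydroxycembr-6-en-16,3-olide (target)
Conditions: O2, visible light, tetraphenylporphyrin (cat.), CH2Cl2, 0 °C; preparative HPLC
Reagents that add atoms: dioxygen, O=O
Why: Schenck ene reaction in which singlet oxygen adds suprafacially at C8 on the exposed face of the E C7=C8 alkene with abstraction of a C6 hydrogen and shift of the double bond to 6E, so C8 is set by substrate (peripheral-attack) control and the 8S hydroperoxide is separated by HPLC from its 8R epimer and the C7-hydroperoxide regioisomers.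

**Compound list**
1 | (R)-(−)-carvone, (5R)-2-methyl-5-(prop-1-en-2-yl)cyclohex-2-en-1-one | CC1=CC[C@H](CC1=O)C(C)=C | starting material
2 | (1R,5R)-cis-carveol, (1R,5R)-2-methyl-5-(prop-1-en-2-yl)cyclohex-2-en-1-ol | CC1=CC[C@H](C[C@H]1O)C(C)=C | intermediate
3 | borane adduct of 2: O-(9-BBN) borinate at the ring oxygen and B-alkyl-9-BBN at the side-chain CH2 (side-chain epimers) | CC1=CC[C@H](C[C@H]1OB1C2CCCC1CCC2)C(C)CB1C2CCCC1CCC2 | intermediate (not isolated)
4 | (1R,5R)-5-[(2RS)-1-hydroxypropan-2-yl]-2-methylcyclohex-2-en-1-ol | CC1=CC[C@H](C[C@H]1O)C(C)CO | intermediate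
5 | (1R,5R)-4,8-dimethyl-2-oxabicyclo[3.3.1]non-7-en-3-ol, bridged lactol (C3 and C4 epimers) | CC1=CC[C@@H]2C[C@H]1OC(O)C2C | intermediate (not isolated)
6 | (1R,5R)-4,8-dimethyl-2-oxabicyclo[3.3.1]non-7-en-3-one (C4 epimers) | CC1=CC[C@@H]2C[C@H]1OC(=O)C2C | intermediate
7 | (4S,6R)-6-acetyl-3-methyl-4-(2-oxoethyl)oxan-2-one (C3 epimers) | CC1C(=O)O[C@H](C[C@H]1CC=O)C(C)=O | intermediate (not isolated)
8 | (4R,6R)-6-acetyl-4-(2-hydroxyethyl)-3-methyloxan-2-one (C3 epimers) | CC1C(=O)O[C@H](C[C@H]1CCO)C(C)=O | intermediate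
9 | (4S,6R)-6-acetyl-4-(2-iodoethyl)-3-methyloxan-2-one (C3 epimers) | CC1C(=O)O[C@H](C[C@H]1CCI)C(C)=O | intermediate
10 | but-2-yn-1-ol | CC#CCO | starting material
11 | tert-butyl(but-2-yn-1-yloxy)dimethylsilane | CC#CCO[Si](C)(C)C(C)(C)C | intermediate
12 | (E)-alkenylzirconocene chloride, Cp2Zr(Cl) on the methyl-bearing alkene carbon, trans to CH2OTBS | C/C(=C\CO[Si](C)(C)C(C)(C)C)[Zr](Cl)(C1C=CC=C1)C1C=CC=C1 | intermediate (not isolated)
13 | tert-butyl{[(2E)-3-iodobut-2-en-1-yl]oxy}dimethylsilane | C/C(I)=C\CO[Si](C)(C)C(C)(C)C | intermediate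
14 | (2E)-3-iodobut-2-en-1-ol | C/C(I)=C\CO | intermediate
15 | (2E)-1-bromo-3-iodobut-2-ene | C/C(I)=C\CBr | intermediate
16 | (2E)-2-iodo-6-methylhepta-2,6-diene | C/C(I)=C\CCC(C)=C | intermediate
17 | alkylzinc iodide from 9, (4S,6R)-6-acetyl-4-[2-(iodozincio)ethyl]-3-methyloxan-2-one (C3 epimers) | CC1C(=O)O[C@H](C[C@H]1CC[Zn]I)C(C)=O | intermediate (not isolated)
18 | (4R,6R)-6-acetyl-4-[(3E)-3,7-dimethylocta-3,7-dien-1-yl]-3-methyloxan-2-one (C3 epimers) | CC1C(=O)O[C@H](C[C@H]1CC/C(C)=C/CCC(C)=C)C(C)=O | intermediate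
19 | (4R,6R)-4-[(3E)-3,7-dimethylocta-3,7-dien-1-yl]-6-[(2S)-2-hydroxyhex-5-en-2-yl]-3-methyloxan-2-one (C3 epimers) | CC1C(=O)O[C@H](C[C@H]1CC/C(C)=C/CCC(C)=C)[C@@](C)(O)CCC=C | intermediate
20 | (4R,6R)-6-[(2S)-2-hydroxyhex-5-en-2-yl]-3-methyl-4-{2-[(2S,3S)-2-methyl-3-(3-methylbut-3-en-1-yl)oxiran-2-yl]ethyl}oxan-2-one (C3 epimers) | CC1C(=O)O[C@H](C[C@H]1CC[C@]1(C)O[C@H]1CCC(C)=C)[C@@](C)(O)CCC=C | intermediate
21 | (1R,3R,4S,7E,11S,12S)-11,12-epoxy-4-hydroxycembr-7-en-16,3-olide, C15 epimers | CC1C(=O)O[C@@H]2C[C@H]1CC[C@]1(C)O[C@H]1CC/C(C)=C/CC[C@]2(C)O | intermediate (not isolated)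
22 | (1R,3R,4S,7E,11S,12S,15S)-11,12-epoxy-4-hydroxycembr-7-en-16,3-olide | C[C@@H]1C(=O)O[C@@H]2C[C@H]1CC[C@]1(C)O[C@H]1CC/C(C)=C/CC[C@]2(C)O | intermediate
23 | (1R,3R,4S,6E,8S,11S,12S,15S)-11,12-epoxy-8-hydroperoxy-4-hydroxycembr-6-en-16,3-olide | C[C@@H]1C(=O)O[C@@H]2C[C@H]1CC[C@]1(C)O[C@H]1CC[C@](C)(OO)/C=C/C[C@]2(C)O | target

**Step count**
Total: 15 steps. Longest linear sequence: 10 steps (steps 1–5 then 11–15 from (R)-carvone; the but-2-yn-1-ol branch, steps 6–10 then 11–15, is also 10).

**Three steps most likely to fail**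

Step 14 (ring-closing metathesis to a trisubstituted macrocyclic alkene: slow, and the E/Z ratio is not under firm control). The fallback closes the ring by an intramolecular B-alkyl Suzuki–Miyaura coupling with the E geometry fixed beforehand. It sets out from bromide 15 and zinc reagent 17 and returns at macrocycle 21, which is epimerised with DBU to 22 as in step 14. Lithiated 1-(trimethylsilyl)propyne is alkylated with 15 to give trimethyl[(5E)-6-iodohept-5-en-1-yn-1-yl]silane F11, and K2CO3/MeOH gives (5E)-6-iodohept-5-en-1-yne F12. Zirconium-catalysed carboalumination (Me3Al, Cp2ZrCl2) gives the (E)-alkenyldimethylalane F13, which NBS converts into (1E,5E)-1-bromo-6-iodo-2-methylhepta-1,5-diene F14. Negishi coupling of 17 with F14 takes place only at the carbon–iodine bond and gives the bromodienyl keto lactone F15. Vinylmagnesium bromide adds as in step 12 to give the vinyl carbinol F16, and Shi epoxidation as in step 13 gives the epoxide F17. 9-BBN hydroborates the terminal vinyl group to the B-alkyl-9-BBN F18, and PdCl2(dppf)/Cs2CO3 at high dilution couples it with the vinyl bromide to give 21.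

Step 15 (the ene reaction can also abstract a C19 methyl hydrogen to give the C7 hydroperoxide, and the facial selectivity at C8 is set only by the macrocycle).

Step 12 (the 4S/4R ratio depends on the lactone oxygen not chelating magnesium, and the α-acyloxy ketone can enolise). The fallback exchanges the roles of methyl and butenyl and uses Cram-chelate control; it sets out from diol 4 and returns at 19. NaH/4-methoxybenzyl chloride gives the bis(4-methoxybenzyl) ether F1. Ozonolysis with PPh3 gives the keto aldehyde F2, and NaBH(OAc)3 gives the hydroxy ketone F3. I2/PPh3/imidazole gives the iodide F4, and zinc insertion gives the alkylzinc iodide F5, which is coupled with 16 as in step 11 to the dienyl methyl ketone F6. LDA then allyl bromide alkylates the methyl group (kinetic enolate) to give the butenyl ketone F7. MeMgBr in Et2O/CH2Cl2 at −78 °C adds through the five-membered magnesium chelate with the C3 ether oxygen, anti to C2, to give the 4S carbinol F8. DDQ gives the triol F9, and TEMPO/PhI(OAc)2 closes the lactone through the lactol F10 to give 19.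

**Further compounds**
F1 | step 12 | bis(4-methoxybenzyl) ether of 4 | CC1=CC[C@H](C[C@H]1OCc1ccc(OC)cc1)C(C)COCc1ccc(OC)cc1
F2 | step 12 | 3,7-bis[(4-methoxybenzyl)oxy]-6-methyl-5-(2-oxoethyl)heptan-2-one | CC(=O)[C@H](OCc1ccc(OC)cc1)C[C@@H](CC=O)C(C)COCc1ccc(OC)cc1
F3 | step 12 | 5-(2-hydroxyethyl)-3,7-bis[(4-methoxybenzyl)oxy]-6-methylheptan-2-one | CC(=O)[C@H](OCc1ccc(OC)cc1)C[C@@H](CCO)C(C)COCc1ccc(OC)cc1
F4 | step 12 | 5-(2-iodoethyl)-3,7-bis[(4-methoxybenzyl)oxy]-6-methylheptan-2-one | CC(=O)[C@H](OCc1ccc(OC)cc1)C[C@@H](CCI)C(C)COCc1ccc(OC)cc1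
F5 | step 12 | alkylzinc iodide from F4 | CC(=O)[C@H](OCc1ccc(OC)cc1)C[C@@H](CC[Zn]I)C(C)COCc1ccc(OC)cc1
F6 | step 12 | (8E)-5-{1-[(4-methoxybenzyl)oxy]propan-2-yl}-3-[(4-methoxybenzyl)oxy]-8,12-dimethyltrideca-8,12-dien-2-one | CC(=O)[C@H](OCc1ccc(OC)cc1)C[C@@H](CC/C(C)=C/CCC(C)=C)C(C)COCc1ccc(OC)cc1
F7 | step 12 | butenyl ketone, the C5-allylated derivative of F6 | C=CCCC(=O)[C@H](OCc1ccc(OC)cc1)C[C@@H](CC/C(C)=C/CCC(C)=C)C(C)COCc1ccc(OC)cc1
F8 | step 12 | (4S)-tertiary carbinol from methyl addition to F7 | C=CCC[C@](C)(O)[C@H](OCc1ccc(OC)cc1)C[C@@H](CC/C(C)=C/CCC(C)=C)C(C)COCc1ccc(OC)cc1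
F9 | step 12 | triol from F8 after removal of both 4-methoxybenzyl groups | C=CCC[C@](C)(O)[C@H](O)C[C@@H](CC/C(C)=C/CCC(C)=C)C(C)CO
F10 | step 12 | lactol corresponding to 19 | CC1C(O)O[C@H](C[C@H]1CC/C(C)=C/CCC(C)=C)[C@@](C)(O)CCC=C
F11 | step 14 | trimethyl[(5E)-6-iodohept-5-en-1-yn-1-yl]silane | C/C(I)=C\CCC#C[Si](C)(C)C
F12 | step 14 | (5E)-6-iodohept-5-en-1-yne | C/C(I)=C\CCC#C
F13 | step 14 | [(1E,5E)-6-iodo-2-methylhepta-1,5-dien-1-yl]dimethylalane | C/C(I)=C\CC/C(C)=C/[Al](C)C
F14 | step 14 | (1E,5E)-1-bromo-6-iodo-2-methylhepta-1,5-diene | C/C(I)=C\CC/C(C)=C/Br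
F15 | step 14 | 6-acetyl-4-[(3E,7E)-8-bromo-3,7-dimethylocta-3,7-dien-1-yl]-3-methyloxan-2-one | CC1C(=O)O[C@H](C[C@H]1CC/C(C)=C/CC/C(C)=C/Br)C(C)=O
F16 | step 14 | vinyl carbinol, 6-[(2S)-2-hydroxybut-3-en-2-yl] analogue of F15 | CC1C(=O)O[C@H](C[C@H]1CC/C(C)=C/CC/C(C)=C/Br)[C@@](C)(O)C=C
F17 | step 14 | (11S,12S)-epoxide of F16 | CC1C(=O)O[C@H](C[C@H]1CC[C@]1(C)O[C@H]1CC/C(C)=C/Br)[C@@](C)(O)C=C
F18 | step 14 | B-alkyl-9-BBN from hydroboration of the vinyl group of F17 | CC1C(=O)O[C@H](C[C@H]1CC[C@]1(C)O[C@H]1CC/C(C)=C/Br)[C@@](C)(O)CCB1C2CCCC1CCC2
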